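Ring A of the flavonol (C4a, C5, C6, C7, C8, C8a), with oxygen on C5, C7 and C8a and the C4 carbonyl on C4a, is the folded form of a linear 3,5,7-triketo ester. The route therefore rests on one C–C disconnection, C4a–C5. An intramolecular Claisen condensation turns the open-chain methyl triketo ester with a 4-methoxycinnamoyl end into the acylphloroglucinol (chalcone). This creates ring A, its three phenols and the correctly placed C4 ketone in one operation. The precursor is assembled from triacetic acid lactone and methyl 4-methoxycinnamate. The chalcone is then oxidised to the flavone, hydroxylated at C3, sulfated and deprotected.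

Key step: step 3

Remark: the target has no stereocentre and is achiral, so no enantiocontrol is needed; the only stereo-elements on the way are the E alkene of the cinnamoyl unit and racemic, transient ring-C intermediates.
Remark: the target is drawn as the free hydrogen sulfate; the sulfate is carried as its triethylammonium salt and converted to the acid form only in the last operation, because the salt is the form that stores well.

Step 1
Reactants: 1 4-hydroxy-6-methyl-2H-pyran-2-one (triacetic acid lactone)
Product: 2 methyl 3,5-dioxohexanoate
Conditions: Mg(OMe)2 (2.5 equiv), MeOH, reflux; cold 1 M HCl work-up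
Reagents that add atoms: magnesium methoxide, [Mg+2].[O-]C.[O-]C
Why: Methoxide opens the lactone by acyl–oxygen cleavage (methanolysis of an enol lactone), and the magnesium chelate of the resulting β,δ-diketo ester is protected from recyclisation and retro-Claisen cleavage until the acidic work-up.

Step 2
Reactants: 2 methyl 3,5-dioxohexanoate; 3 methyl (E)-4-methoxycinnamate (0.45 equiv relative to 2)
Product: 5 methyl (E)-9-(4-methoxyphenyl)-3,5,7-trioxonon-8-enoate, via trilithium trienolate 4 (not isolated)
Conditions: LDA (3.1 equiv per 2), THF, −78 → 0 °C; then 3, −78 → −20 °C; inverse quench into AcOH/THF at −78 °C; crude product kept cold and used at once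
Reagents that add atoms: none
Why: This is a crossed Claisen acylation of a polyanion, in which the terminal C6 carbanion of the trienolate (the last formed and most nucleophilic site) adds 1,2 to the ester carbonyl of 3, the hard lithium-bound carbanion and the donor-deactivated β-carbon of the anisyl acrylate disfavouring conjugate addition, while the ester of 4 is masked as its enolate and cannot self-condense and the second equivalent of 4 takes up the acidic C6 proton of the product.

Step 3
Reactants: 5 methyl (E)-9-(4-methoxyphenyl)-3,5,7-trioxonon-8-enoate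
Product: 7 2',4',6'-trihydroxy-4-methoxychalcone, via 2-acylcyclohexane-1,3,5-trione 6 (not isolated)
Conditions: NaOMe (6 equiv), anhydrous MeOH, 0 °C → rt, Ar; then poured into ice-cold 1 M HCl (pH 2–3), rapid extraction
Reagents that add atoms: none
Why: In excess methoxide the C5/C7 β-diketone is fully enolised and chain carbon C6 attacks the ester carbonyl C1; methoxide is expelled to give the triketone 6, which enolises three times to the aromatic phloroglucinol (chain C6 becomes C4a and chain C1 becomes C5 of the flavonoid, so the new bond is C4a–C5). The closest known reaction type is the intramolecular Claisen (Dieckmann-type) C-acylation of 3,5,7-triketo esters to acylphloroglucinols, the laboratory counterpart of the chalcone-synthase ring closure. Ring A closes in the 6-exo-trig mode (6-enolexo), the ester C=O lying outside the new ring. No stereocentre is formed and the E alkene is not touched. The step needs C-acylation at C1 to beat the aldol closure of C2 onto the C7 carbonyl (a styryl resorcylate) and O-acylation to a 4-hydroxy-2-pyranone. This is secured because C7 is an enolised, anisyl-conjugated vinylogous carbonyl of low electrophilicity, because any aldol adduct reverts under strong base whereas loss of methoxide and aromatisation are irreversible, and because methoxide in dry methanol cannot saponify the methyl ester to an unreactive carboxylate.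

Step 4
Reactants: 7 2',4',6'-trihydroxy-4-methoxychalcone
Product: 10 acacetin (5,7-dihydroxy-4'-methoxyflavone), via isosakuranetin 8 (not isolated), via 3-iodoisosakuranetin 9 (not isolated)
Conditions: I2 (1.05 equiv), pyridine, 95 °C; aq. Na2S2O3 then dilute HCl work-up
Reagents that add atoms: none
Why: Pyridine first closes ring C by 6-endo-trig oxa-Michael addition of a 2'-hydroxyl (chalcone–flavanone isomerisation, racemic C2), and iodine then iodinates C3 α to the C4 ketone and pyridine eliminates HI (iodine/pyridine dehydrogenation of flavanones), so that any flavanone already present in 7 converges on the same flavone.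

Step 5
Reactants: 10 acacetin
Product: 11 5,7-bis(benzyloxy)-4'-methoxyflavone
Conditions: BnBr (3 equiv), K2CO3 (4 equiv), nBu4NI (cat.), DMF, 70 °C
Reagents that add atoms: benzyl bromide, BrCc1ccccc1
Why: Williamson etherification caps the 7-OH quickly and the chelated 5-OH under the forcing conditions (excess bromide, iodide catalysis, warm DMF), so that both ring-A phenols are protected and no regioselectivity is required.

Step 6
Reactants: 11 5,7-bis(benzyloxy)-4'-methoxyflavone
Product: 13 5,7-bis(benzyloxy)-3-hydroxy-4'-methoxyflavone, via flavone 2,3-epoxide 12 (not isolated)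
Conditions: DMDO (ca. 0.07 M in acetone, 3 equiv), CH2Cl2, 0 °C → rt, dark; concentrate; p-TsOH·H2O (0.1 equiv), CH2Cl2, rt
Reagents that add atoms: dimethyldioxirane, CC1(C)OO1
Why: Dimethyldioxirane epoxidises the C2=C3 bond of fully O-protected flavones (electrophilic epoxidation), and acid opens the racemic epoxide at C2 to the cation stabilised by O1 and the anisyl ring, which loses H3 to give the 3-hydroxyflavone and erases both epoxide stereocentres.

Step 7
Reactants: 13 5,7-bis(benzyloxy)-3-hydroxy-4'-methoxyflavone
Product: 14 triethylammonium 5,7-bis(benzyloxy)-2-(4-methoxyphenyl)-4-oxo-4H-chromen-3-yl sulfate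
Conditions: SO3·NEt3 (4 equiv), DMF, 40 °C; MeOH quench; chromatography on silica with 1% Et3N in the eluent
Reagents that add atoms: sulfur trioxide–triethylamine complex, CC[N+](CC)(CC)S(=O)(=O)[O-]
Why: O-Sulfonation with a sulfur trioxide–amine complex can only occur at the 3-OH, the single free hydroxyl now that O5 and O7 are benzylated, and the sulfate monoester is isolated as its stable triethylammonium salt.

Step 8
Reactants: 14 triethylammonium 5,7-bis(benzyloxy)-2-(4-methoxyphenyl)-4-oxo-4H-chromen-3-yl sulfate
Product: 15 kaempferide 3-O-sulfate (5,7-dihydroxy-2-(4-methoxyphenyl)-4-oxo-4H-chromen-3-yl hydrogen sulfate)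
Conditions: H2 (1 atm), 10% Pd/C, THF/MeOH, rt; filter; Dowex 50W (H+ form), MeOH/H2O, 0 °C; lyophilise
Reagents that add atoms: none
Why: Catalytic hydrogenolysis cleaves both benzyl aryl ethers while the sulfate monoester salt, the aryl methyl ether and the flavonol C2=C3 bond are inert to H2/Pd at 1 atm, and a brief cold pass through the acidic resin exchanges triethylammonium for a proton.

Compound list
1 | 4-hydroxy-6-methyl-2H-pyran-2-one (triacetic acid lactone) | Cc1cc(O)cc(=O)o1 | starting material
2 | methyl 3,5-dioxohexanoate | COC(=O)CC(=O)CC(C)=O | intermediate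
3 | methyl (E)-4-methoxycinnamate | COC(=O)/C=C/c1ccc(OC)cc1 | starting material
4 | trilithium trienolate of methyl 3,5-dioxohexanoate | [Li+].[Li+].[Li+].C=C([O-])C=C([O-])C=C([O-])OC | intermediate (not isolated)
5 | methyl (E)-9-(4-methoxyphenyl)-3,5,7-trioxonon-8-enoate | COC(=O)CC(=O)CC(=O)CC(=O)/C=C/c1ccc(OC)cc1 | intermediate
6 | 2-[(E)-3-(4-methoxyphenyl)prop-2-enoyl]cyclohexane-1,3,5-trione | COc1ccc(/C=C/C(=O)C2C(=O)CC(=O)CC2=O)cc1 | intermediate (not isolated)
7 | 2',4',6'-trihydroxy-4-methoxychalcone, (E)-3-(4-methoxyphenyl)-1-(2,4,6-trihydroxyphenyl)prop-2-en-1-one | COc1ccc(/C=C/C(=O)c2c(O)cc(O)cc2O)cc1 | intermediate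
8 | isosakuranetin, 5,7-dihydroxy-4'-methoxyflavanone (racemic at C2) | COc1ccc(C2CC(=O)c3c(O)cc(O)cc3O2)cc1 | intermediate (not isolated)
9 | 3-iodoisosakuranetin, 5,7-dihydroxy-3-iodo-4'-methoxyflavanone (racemic) | COc1ccc(C2Oc3cc(O)cc(O)c3C(=O)C2I)cc1 | intermediate (not isolated)
10 | acacetin, 5,7-dihydroxy-4'-methoxyflavone | COc1ccc(-c2cc(=O)c3c(O)cc(O)cc3o2)cc1 | intermediate
11 | 5,7-bis(benzyloxy)-4'-methoxyflavone | COc1ccc(-c2cc(=O)c3c(OCc4ccccc4)cc(OCc4ccccc4)cc3o2)cc1 | intermediate
12 | 5,7-bis(benzyloxy)-4'-methoxyflavone 2,3-epoxide (racemic, cis-fused) | COc1ccc(cc1)C12OC1C(=O)c1c(OCc3ccccc3)cc(OCc3ccccc3)cc1O2 | intermediate (not isolated)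
13 | 5,7-bis(benzyloxy)-3-hydroxy-4'-methoxyflavone (5,7-di-O-benzylkaempferide) | COc1ccc(-c2oc3cc(OCc4ccccc4)cc(OCc4ccccc4)c3c(=O)c2O)cc1 | intermediate
14 | triethylammonium 5,7-bis(benzyloxy)-2-(4-methoxyphenyl)-4-oxo-4H-chromen-3-yl sulfate | COc1ccc(-c2oc3cc(OCc4ccccc4)cc(OCc4ccccc4)c3c(=O)c2OS(=O)(=O)[O-])cc1.CC[NH+](CC)CC | intermediate
15 | kaempferide 3-O-sulfate | COc1ccc(-c2oc3cc(O)cc(O)c3c(=O)c2OS(=O)(=O)O)cc1 | target

Total step count: 8. Longest linear sequence: 8 steps (1 → 15).

Steps most likely to fail

Step 3. The ring closure may leave the Claisen path: chain C2 may add to the C7 carbonyl (aldol closure), the chain may lactonise through oxygen, or methoxide may fragment it by retro-Claisen cleavage. The fallback no longer builds ring A but takes it from a ready-made arene. It sets out from 3, which is saponified (LiOH, THF/H2O) to (E)-4-methoxycinnamic acid F1 and converted with oxalyl chloride and catalytic DMF into (E)-4-methoxycinnamoyl chloride F2. Friedel–Crafts C-acylation of commercial phloroglucinol with F2 (AlCl3, nitrobenzene, rt) should give the acylphloroglucinol 7, which closes under the Lewis-acid conditions and the acidic work-up to the flavanone. The fallback comes back to the route at 8, which is treated with iodine in pyridine as in step 4.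

Step 2. The trienolate may add in the conjugate sense to the acrylate, or be consumed by proton transfer before acylation is complete. The fallback masks the future ester as a dioxinone and releases the triketo ester under neutral thermal conditions. It sets out from 3, which is converted (MeNH(OMe)·HCl, iPrMgCl, THF, −20 °C) into the Weinreb amide (E)-N-methoxy-3-(4-methoxyphenyl)-N-methylprop-2-enamide F3. Commercial 2,2,6-trimethyl-4H-1,3-dioxin-4-one is acetylated at its 6-methyl group (LiHMDS, then acetyl chloride, THF, −78 °C) to 2,2-dimethyl-6-(2-oxopropyl)-4H-1,3-dioxin-4-one F4. Treatment of F4 with LDA (2.2 equiv, THF, −78 °C) and then F3 should acylate the terminal methyl and give 6-[(5E)-6-(4-methoxyphenyl)-2,4-dioxohex-5-en-1-yl]-2,2-dimethyl-4H-1,3-dioxin-4-one F5. Heating F5 in toluene with methanol (110 °C) expels acetone by retro-[4+2] reaction, and the acylketene (8E)-9-(4-methoxyphenyl)nona-1,8-diene-1,3,5,7-tetrone F6 is trapped by methanol. The fallback comes back to the route at 5, just before the key step.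

Step 6. Epoxidation of the electron-poor C2=C3 bond may be too slow to outrun oxidation at the benzylic C–H bonds or on the anisyl ring. The fallback installs the oxygen through a C3 carbanion instead. It sets out from 11: LDA (THF, −78 °C) removes H3, trimethyl borate traps the vinyl anion as dimethyl [5,7-bis(benzyloxy)-2-(4-methoxyphenyl)-4-oxo-4H-chromen-3-yl]boronate F7, and H2O2/AcOH in the same flask oxidises the C–B bond. The fallback comes back to the route at 13.

Further compounds
F1 | step 3 | (E)-4-methoxycinnamic acid | COc1ccc(/C=C/C(=O)O)cc1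
F2 | step 3 | (E)-4-methoxycinnamoyl chloride | COc1ccc(/C=C/C(=O)Cl)cc1
F3 | step 2 | (E)-N-methoxy-3-(4-methoxyphenyl)-N-methylprop-2-enamide | CON(C)C(=O)/C=C/c1ccc(OC)cc1
F4 | step 2 | 2,2-dimethyl-6-(2-oxopropyl)-4H-1,3-dioxin-4-one | CC(=O)CC1=CC(=O)OC(C)(C)O1
F5 | step 2 | 6-[(5E)-6-(4-methoxyphenyl)-2,4-dioxohex-5-en-1-yl]-2,2-dimethyl-4H-1,3-dioxin-4-one | COc1ccc(/C=C/C(=O)CC(=O)CC2=CC(=O)OC(C)(C)O2)cc1
F6 | step 2 | (8E)-9-(4-methoxyphenyl)nona-1,8-diene-1,3,5,7-tetrone | COc1ccc(/C=C/C(=O)CC(=O)CC(=O)C=C=O)cc1
F7 | step 6 | dimethyl [5,7-bis(benzyloxy)-2-(4-methoxyphenyl)-4-oxo-4H-chromen-3-yl]boronate | COc1ccc(-c2oc3cc(OCc4ccccc4)cc(OCc4ccccc4)c3c(=O)c2B(OC)OC)cc1
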